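**Plan**
- Numbering the lactone O1, C2(=O), C3=C4, C5, C6, C7 and calling the carbinol carbon on C7 C1′, the unit C4–C5–C6–C7 (oxygen on C7, carbonyl-level C4, C1′–OH next door) is a ring-opened, oxidised 2-furyl carbinol (furan C2–C5 = C7–C4). This is what an Achmatowicz rearrangement delivers.
- The retrosynthesis cuts, in order: C3=C4 (intramolecular Horner–Wadsworth–Emmons), the O1–C2 ester bond, the C3–CH2 side-chain bond (phosphonoacetate alkylation), C7–CH3, the pyranone back to the furyl carbinol, and the C1′–furan bond.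
- Forward: nerol is cut down to an aldehyde and joined to furan. The furyl carbinol is rearranged to a temporary pyranone ring, which is methylated at C7, acylated on the C7 oxygen and alkylated with an iodide made by Still–Gennari olefination. Acid then opens the pyran, and the oxepinone, the only ring of the target, closes last.
- Stereochemistry: C1′ (R) comes from asymmetric transfer hydrogenation of the furyl ketone, and C7 (R) from equatorial methyl delivery to the pyranone chair, trans to the C1′ side chain. One Z-alkene comes from nerol, the other from the Still–Gennari step, and the ring alkene is cis by ring size.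

Key step: step 7

Remark: the anomeric carbon of the pyran intermediates and the phosphonate-bearing carbon are carried as unseparated mixtures, because both become sp2 centres in the last step.

**Route**

Step 1
Reactants: 1 nerol
Product: 2 tert-butyl{[(2Z)-3,7-dimethylocta-2,6-dien-1-yl]oxy}dimethylsilane
Conditions: TBSCl, imidazole, DMF, 0 °C → rt
Reagents that add atoms: tert-butyldimethylsilyl chloride, CC(C)(C)[Si](C)(C)Cl
Why: Imidazole-promoted O-silylation of the primary allylic alcohol; the Z-alkene is not touched.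

Step 2
Reactants: 2 neryl silyl ether
Product: 3 tert-butyl{[(2Z)-5-(3,3-dimethyloxiran-2-yl)-3-methylpent-2-en-1-yl]oxy}dimethylsilane (racemic)
Conditions: mCPBA (1.0 equiv), CH2Cl2, −20 → 0 °C
Reagents that add atoms: 3-chloroperoxybenzoic acid, OOC(=O)c1cccc(Cl)c1
Why: Prilezhaev epoxidation with one equivalent of peracid should favour the isopropylidene alkene, which is more electron-rich than the 2,3-alkene carrying the inductively withdrawing allylic silyloxy group; the epoxide is racemic, which does not matter because both its carbons lose their stereochemistry in step 3.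

Step 3
Reactants: 3 epoxide
Product: 5 (4Z)-6-(tert-butyldimethylsilyloxy)-4-methylhex-4-enal, via glycol 4 (not isolated)
Conditions: H5IO6, THF–Et2O, 0 °C
Reagents that add atoms: none
Why: Periodic acid hydrolyses the epoxide to glycol 4 and cleaves it at once (Malaprade glycol cleavage), releasing acetone and leaving the Z-alkene and the silyl ether intact at 0 °C.

Step 4
Reactants: 5 aldehyde; 6 furan
Product: 8 rac-(4Z)-6-(tert-butyldimethylsilyloxy)-1-(furan-2-yl)-4-methylhex-4-en-1-ol, via 2-furyllithium 7 (not isolated)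
Conditions: furan, n-BuLi, THF, 0 °C; then 5, −78 °C; aq. NH4Cl
Reagents that add atoms: none
Why: α-Lithiation of furan and 1,2-addition of the 2-furyllithium to the aldehyde form the C1′–furan bond; the carbinol is racemic here and is reset in steps 5 and 6.

Step 5
Reactants: 8 racemic furyl carbinol
Product: 9 (4Z)-6-(tert-butyldimethylsilyloxy)-1-(furan-2-yl)-4-methylhex-4-en-1-one
Conditions: MnO2, CH2Cl2, rt
Reagents that add atoms: none
Why: MnO2 oxidation of a furyl (benzylic-type) carbinol to the ketone; the silylated allylic oxygen and the alkene are inert.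

Step 6
Reactants: 9 furyl ketone
Product: 10 (1R,4Z)-6-(tert-butyldimethylsilyloxy)-1-(furan-2-yl)-4-methylhex-4-en-1-ol
Conditions: RuCl(p-cymene)[(R,R)-TsDPEN] (1 mol %), HCO2H–Et3N (5:2), CH2Cl2, rt
Reagents that add atoms: none
Why: Noyori asymmetric transfer hydrogenation; the (R,R)-diamine catalyst differentiates the heteroaryl from the alkyl substituent as it does for aryl alkyl ketones and should deliver hydride to the face that gives the (R)-carbinol, which is C1′ of the target.

Step 7
Reactants: 10 (R)-furyl carbinol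
Product: 13 (2R)-2-[(3Z)-5-(tert-butyldimethylsilyloxy)-3-methylpent-3-en-1-yl]-6-hydroxy-2H-pyran-3(6H)-one (anomeric mixture), via dihydroxydihydrofuran 11 (not isolated), via cis-enedione 12 (not isolated)
Conditions: NBS (1.05 equiv), NaHCO3, NaOAc, THF–H2O (4:1), 0 °C
Reagents that add atoms: water, O
Why: NBS brominates the electron-rich furan at its free α-carbon (the future C4) and water is taken up at both α-carbons to give the 2,5-dihydroxy-2,5-dihydrofuran 11, which opens to the cis-enedione 12 with a ketone at the future C7 and an aldehyde at the future C4. The C1′ hydroxyl then adds to the aldehyde in a 6-exo-trig hemiacetalisation, the one new skeletal C–O bond, and closes the 6-hydroxy-2H-pyran-3(6H)-one; this is the Achmatowicz oxidative rearrangement of 2-furyl carbinols. The only new stereocentre is the anomeric carbon, which forms as an equilibrating mixture under thermodynamic (anomeric) control and is removed later, while C1′ keeps its R configuration because none of its bonds is broken. The step needs chemoselectivity for the furan over the trisubstituted side-chain alkene: the furan is by far the more nucleophilic π-system, the alkene is deactivated by its allylic silyloxy group, and one equivalent of NBS at 0 °C in bicarbonate/acetate buffer should keep bromohydrin formation and acid-induced silyl loss from competing. The ring so formed ties up the C1′ oxygen as the ring oxygen and so distinguishes it from the C7 oxygen in every later step.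

Step 8
Reactants: 13 pyranone lactol
Product: 14 (2R)-2-[(3Z)-5-(tert-butyldimethylsilyloxy)-3-methylpent-3-en-1-yl]-6-methoxy-2H-pyran-3(6H)-one (anomeric mixture)
Conditions: MeI, Ag2O, CH2Cl2, rt, dark
Reagents that add atoms: iodomethane, CI
Why: Purdie-type O-methylation of the lactol hydroxyl under neutral conditions turns the hemiacetal into a methyl acetal that masks the future C4 aldehyde; the anomeric ratio is of no consequence.

Step 9
Reactants: 14 methyl acetal enone
Product: 15 (2R)-2-[(3Z)-5-(tert-butyldimethylsilyloxy)-3-methylpent-3-en-1-yl]-6-methoxyoxan-3-one (anomeric mixture)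
Conditions: [(Ph3P)CuH]6 (0.4 equiv), H2O, benzene, rt
Reagents that add atoms: none
Why: Conjugate reduction of the enone by the phosphine-stabilised copper hydride (1,4-hydride delivery, protonation by water), which leaves the isolated trisubstituted alkene, the ketone and the acetal alone.

Step 10
Reactants: 15 pyranone
Product: 16 (2R,3R)-2-[(3Z)-5-(tert-butyldimethylsilyloxy)-3-methylpent-3-en-1-yl]-6-methoxy-3-methyloxan-3-ol (anomeric mixture)
Conditions: MeLi, ClTi(OiPr)3, Et2O, −40 °C; then 15, −40 → 0 °C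
Reagents that add atoms: methyllithium (transferred as MeTi(OiPr)3), [Li]C
Why: Organotitanium 1,2-addition to the ketone: the bulky, non-basic MeTi(OiPr)3 should attack the chair (side chain equatorial) along the equatorial trajectory, placing the methyl equatorial and trans to the C1′ side chain and the new hydroxyl axial, which is the 7R configuration, while its low basicity avoids enolisation and epimerisation at C1′.

Step 11
Reactants: 16 tertiary alcohol; 17 diethylphosphonoacetic acid
Product: 18 (2R,3R)-2-[(3Z)-5-(tert-butyldimethylsilyloxy)-3-methylpent-3-en-1-yl]-6-methoxy-3-methyloxan-3-yl 2-(diethoxyphosphoryl)acetate (anomeric mixture)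
Conditions: (EtO)2P(O)CH2CO2H, DCC, DMAP, CH2Cl2, 0 °C → rt
Reagents that add atoms: none
Why: Steglich esterification, in which acids with an acidic α-CH such as phosphonoacetic acid acylate even tertiary alcohols under carbodiimide/DMAP activation; only the C7 hydroxyl is free because the C1′ oxygen is the pyran ring oxygen, so the O1–C2 bond forms at the right oxygen.

Step 12
Reactants: 19 3-(tert-butyldimethylsilyloxy)propanal; 20 ethyl 2-[bis(2,2,2-trifluoroethoxy)phosphoryl]propanoate
Product: 21 ethyl (2Z)-5-(tert-butyldimethylsilyloxy)-2-methylpent-2-enoate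
Conditions: KN(SiMe3)2, 18-crown-6, THF, −78 °C
Reagents that add atoms: none
Why: Still–Gennari olefination; the electron-poor trifluoroethyl phosphonate with a dissociated potassium counter-ion eliminates under kinetic control and should give the Z-enoate, with the ester cis to the chain.

Step 13
Reactants: 21 Z-enoate
Product: 22 (2Z)-5-(tert-butyldimethylsilyloxy)-2-methylpent-2-en-1-ol
Conditions: i-Bu2AlH, CH2Cl2, −78 °C
Reagents that add atoms: none
Why: 1,2-Reduction of the α,β-unsaturated ester to the allylic alcohol by i-Bu2AlH, with the alkene geometry retained.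

Step 14
Reactants: 22 Z-allylic alcohol
Product: 23 (2Z)-5-(tert-butyldimethylsilyloxy)-2-methylpent-2-en-1-yl acetate
Conditions: Ac2O, pyridine, DMAP (cat.), CH2Cl2, 0 °C
Reagents that add atoms: acetic anhydride, CC(=O)OC(C)=O
Why: DMAP-catalysed acetylation of the primary allylic alcohol installs the acetate of the target at the fragment stage.

Step 15
Reactants: 23 silyl ether acetate
Product: 24 (2Z)-5-hydroxy-2-methylpent-2-en-1-yl acetate
Conditions: HF·pyridine, THF–pyridine, 0 °C → rt
Reagents that add atoms: none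
Why: Fluoride-mediated Si–O cleavage under weakly acidic conditions that leave the acetate and the alkene geometry intact.

Step 16
Reactants: 24 hydroxy acetate
Product: 25 (2Z)-5-iodo-2-methylpent-2-en-1-yl acetate
Conditions: I2, PPh3, imidazole, CH2Cl2, 0 °C
Reagents that add atoms: iodine, [I][I]
Why: Appel-type iodination; the primary alcohol is activated as an oxyphosphonium ion and displaced by iodide in an SN2 step.

Step 17
Reactants: 18 phosphonoacetate ester; 25 iodide
Product: 26 (2R,3R)-2-[(3Z)-5-(tert-butyldimethylsilyloxy)-3-methylpent-3-en-1-yl]-6-methoxy-3-methyloxan-3-yl (5Z)-7-acetoxy-2-(diethoxyphosphoryl)-6-methylhept-5-enoate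
Conditions: NaH, DMF, 0 °C; then 25, rt → 40 °C
Reagents that add atoms: none
Why: C-Alkylation of the sodium salt of the phosphonoacetate (malonate-type SN2 alkylation) by the primary iodide forms the C3–CH2 bond; the new stereocentre at the phosphonate carbon is uncontrolled and disappears in step 19.

Step 18
Reactants: 26 alkylated phosphonate
Product: 27 (2R,3R)-6-hydroxy-2-[(3Z)-5-hydroxy-3-methylpent-3-en-1-yl]-3-methyloxan-3-yl (5Z)-7-acetoxy-2-(diethoxyphosphoryl)-6-methylhept-5-enoate
Conditions: AcOH–THF–H2O (3:1:1), 40 °C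
Reagents that add atoms: water, O
Why: Acid-catalysed hydrolysis: the tetrahydropyranyl-type methyl acetal, which has no oxygen on its neighbouring carbons, and the primary silyl ether are both cleaved by aqueous acetic acid, while the tertiary ester, the phosphonate, the acetate and the allylic alcohol should survive.

Step 19
Reactants: 27 lactol
Product: 29 (2Z)-5-{(7R)-7-[(1R,4Z)-1,6-dihydroxy-4-methylhex-4-en-1-yl]-7-methyl-2-oxo-2,5,6,7-tetrahydrooxepin-3-yl}-2-methylpent-2-en-1-yl acetate, via open-chain aldehyde 28 (not isolated)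
Conditions: LiCl, DBU, MeCN (0.002 M), rt → 45 °C
Reagents that add atoms: none
Why: Intramolecular Horner–Wadsworth–Emmons olefination under Masamune–Roush conditions: the lactol equilibrates with aldehyde 28, whose formyl carbon (C4) is attacked by the lithium-chelated phosphonate anion to form C3=C4 and close the seven-membered lactone, the ring allowing only the cis alkene of the target, while deprotonation of the phosphonoacetate should deactivate the ester toward transfer to the C1′ hydroxyl.

**Compound list**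
1 | nerol | CC(C)=CCC/C(C)=C\CO | starting material
2 | tert-butyl{[(2Z)-3,7-dimethylocta-2,6-dien-1-yl]oxy}dimethylsilane | CC(C)=CCC/C(C)=C\CO[Si](C)(C)C(C)(C)C | intermediate
3 | tert-butyl{[(2Z)-5-(3,3-dimethyloxiran-2-yl)-3-methylpent-2-en-1-yl]oxy}dimethylsilane (racemic) | CC1(C)OC1CC/C(C)=C\CO[Si](C)(C)C(C)(C)C | intermediate
4 | (6Z)-8-(tert-butyldimethylsilyloxy)-2,6-dimethyloct-6-ene-2,3-diol (racemic, not isolated) | CC(C)(O)C(O)CC/C(C)=C\CO[Si](C)(C)C(C)(C)C | intermediate
5 | (4Z)-6-(tert-butyldimethylsilyloxy)-4-methylhex-4-enal | O=CCC/C(C)=C\CO[Si](C)(C)C(C)(C)C | intermediate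
6 | furan | c1ccoc1 | starting material
7 | 2-furyllithium (not isolated) | [Li]c1ccco1 | intermediate
8 | rac-(4Z)-6-(tert-butyldimethylsilyloxy)-1-(furan-2-yl)-4-methylhex-4-en-1-ol | OC(CC/C(C)=C\CO[Si](C)(C)C(C)(C)C)c1ccco1 | intermediate
9 | (4Z)-6-(tert-butyldimethylsilyloxy)-1-(furan-2-yl)-4-methylhex-4-en-1-one | O=C(CC/C(C)=C\CO[Si](C)(C)C(C)(C)C)c1ccco1 | intermediate
10 | (1R,4Z)-6-(tert-butyldimethylsilyloxy)-1-(furan-2-yl)-4-methylhex-4-en-1-ol | o1cccc1[C@H](O)CC/C(C)=C\CO[Si](C)(C)C(C)(C)C | intermediate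
11 | (1R,4Z)-6-(tert-butyldimethylsilyloxy)-1-(2,5-dihydroxy-2,5-dihydrofuran-2-yl)-4-methylhex-4-en-1-ol (mixture at both ring carbons, not isolated) | OC1OC(O)(C=C1)[C@H](O)CC/C(C)=C\CO[Si](C)(C)C(C)(C)C | intermediate
12 | (2Z,5R,8Z)-10-(tert-butyldimethylsilyloxy)-5-hydroxy-8-methyl-4-oxodeca-2,8-dienal (not isolated) | O=C/C=C\C(=O)[C@H](O)CC/C(C)=C\CO[Si](C)(C)C(C)(C)C | intermediate
13 | (2R)-2-[(3Z)-5-(tert-butyldimethylsilyloxy)-3-methylpent-3-en-1-yl]-6-hydroxy-2H-pyran-3(6H)-one (anomeric mixture) | O=C1C=CC(O)O[C@@H]1CC/C(C)=C\CO[Si](C)(C)C(C)(C)C | intermediate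
14 | (2R)-2-[(3Z)-5-(tert-butyldimethylsilyloxy)-3-methylpent-3-en-1-yl]-6-methoxy-2H-pyran-3(6H)-one (anomeric mixture) | O=C1C=CC(OC)O[C@@H]1CC/C(C)=C\CO[Si](C)(C)C(C)(C)C | intermediate
15 | (2R)-2-[(3Z)-5-(tert-butyldimethylsilyloxy)-3-methylpent-3-en-1-yl]-6-methoxyoxan-3-one (anomeric mixture) | O=C1CCC(OC)O[C@@H]1CC/C(C)=C\CO[Si](C)(C)C(C)(C)C | intermediate
16 | (2R,3R)-2-[(3Z)-5-(tert-butyldimethylsilyloxy)-3-methylpent-3-en-1-yl]-6-methoxy-3-methyloxan-3-ol (anomeric mixture) | COC1CC[C@@](C)(O)[C@@H](CC/C(C)=C\CO[Si](C)(C)C(C)(C)C)O1 | intermediate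
17 | diethylphosphonoacetic acid | OC(=O)CP(=O)(OCC)OCC | starting material
18 | (2R,3R)-2-[(3Z)-5-(tert-butyldimethylsilyloxy)-3-methylpent-3-en-1-yl]-6-methoxy-3-methyloxan-3-yl 2-(diethoxyphosphoryl)acetate (anomeric mixture) | COC1CC[C@@](C)(OC(=O)CP(=O)(OCC)OCC)[C@@H](CC/C(C)=C\CO[Si](C)(C)C(C)(C)C)O1 | intermediate
19 | 3-(tert-butyldimethylsilyloxy)propanal | O=CCCO[Si](C)(C)C(C)(C)C | starting material
20 | ethyl 2-[bis(2,2,2-trifluoroethoxy)phosphoryl]propanoate | CCOC(=O)C(C)P(=O)(OCC(F)(F)F)OCC(F)(F)F | starting material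
21 | ethyl (2Z)-5-(tert-butyldimethylsilyloxy)-2-methylpent-2-enoate | CCOC(=O)/C(C)=C\CCO[Si](C)(C)C(C)(C)C | intermediate
22 | (2Z)-5-(tert-butyldimethylsilyloxy)-2-methylpent-2-en-1-ol | OC/C(C)=C\CCO[Si](C)(C)C(C)(C)C | intermediate
23 | (2Z)-5-(tert-butyldimethylsilyloxy)-2-methylpent-2-en-1-yl acetate | CC(=O)OC/C(C)=C\CCO[Si](C)(C)C(C)(C)C | intermediate
24 | (2Z)-5-hydroxy-2-methylpent-2-en-1-yl acetate | CC(=O)OC/C(C)=C\CCO | intermediate
25 | (2Z)-5-iodo-2-methylpent-2-en-1-yl acetate | CC(=O)OC/C(C)=C\CCI | intermediate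
26 | (2R,3R)-2-[(3Z)-5-(tert-butyldimethylsilyloxy)-3-methylpent-3-en-1-yl]-6-methoxy-3-methyloxan-3-yl (5Z)-7-acetoxy-2-(diethoxyphosphoryl)-6-methylhept-5-enoate (mixture of anomers and of epimers at the phosphonate carbon) | COC1CC[C@@](C)(OC(=O)C(CC/C=C(C)\COC(C)=O)P(=O)(OCC)OCC)[C@@H](CC/C(C)=C\CO[Si](C)(C)C(C)(C)C)O1 | intermediate
27 | (2R,3R)-6-hydroxy-2-[(3Z)-5-hydroxy-3-methylpent-3-en-1-yl]-3-methyloxan-3-yl (5Z)-7-acetoxy-2-(diethoxyphosphoryl)-6-methylhept-5-enoate (mixture of anomers and of epimers at the phosphonate carbon) | OC1CC[C@@](C)(OC(=O)C(CC/C=C(C)\COC(C)=O)P(=O)(OCC)OCC)[C@@H](CC/C(C)=C\CO)O1 | intermediate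
28 | (4R,5R,8Z)-5,10-dihydroxy-4,8-dimethyl-1-oxodec-8-en-4-yl (5Z)-7-acetoxy-2-(diethoxyphosphoryl)-6-methylhept-5-enoate (open-chain tautomer of 27, not isolated) | O=CCC[C@@](C)(OC(=O)C(CC/C=C(C)\COC(C)=O)P(=O)(OCC)OCC)[C@@H](CC/C(C)=C\CO)O | intermediate
29 | (2Z)-5-{(7R)-7-[(1R,4Z)-1,6-dihydroxy-4-methylhex-4-en-1-yl]-7-methyl-2-oxo-2,5,6,7-tetrahydrooxepin-3-yl}-2-methylpent-2-en-1-yl acetate (CNP0286404.1) | CC(=O)OC/C(C)=C\CCC1=CCC[C@](C)([C@H](O)CC/C(C)=C\CO)OC1=O | target

**Count**
Total steps: 19. Longest linear sequence: 14 (steps 1–11 and 17–19, from nerol); the iodide branch is steps 12–16.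

**Steps most likely to fail**

Step 10. Axial methyl delivery may compete, because the ring oxygen removes one of the two syn-axial hydrogens that normally block that face, so facial selectivity could be poor; enolisation of the α-alkoxy ketone would in addition erode C1′. The fallback sets out from 15 and builds the C7 centre in two operations instead of one. Corey–Chaykovsky epoxidation with dimethylsulfoxonium methylide (trimethylsulfoxonium iodide, NaH, DMSO, rt) adds reversibly, and the betaine with the new carbon equatorial should collapse to the spiro-epoxide (3S,4R)-4-[(3Z)-5-(tert-butyldimethylsilyloxy)-3-methylpent-3-en-1-yl]-6-methoxy-1,5-dioxaspiro[2.5]octane F1. Hydride opening at the epoxide methylene with LiBHEt3 in THF at 0 °C then gives the axial tertiary alcohol with equatorial methyl, and the route is rejoined at 16.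

Step 19. The lactol may open too slowly, the acyl group may move from the tertiary C7 oxygen to the free C1′ oxygen in the open form, or the aldehyde may oligomerise instead of cyclising. The fallback sets out from 27 and removes the free C1′ hydroxyl from the olefination.
- Propane-1,3-dithiol with BF3·OEt2 in CH2Cl2 at −40 °C opens the lactol to the dithioacetal (3R,4R,7Z)-1-(1,3-dithian-2-yl)-4,9-dihydroxy-3,7-dimethylnon-7-en-3-yl (5Z)-7-acetoxy-2-(diethoxyphosphoryl)-6-methylhept-5-enoate F2.
- TESOTf and 2,6-lutidine give the bis-silyl ether (3R,4R,7Z)-1-(1,3-dithian-2-yl)-3,7-dimethyl-4,9-bis(triethylsilyloxy)non-7-en-3-yl (5Z)-7-acetoxy-2-(diethoxyphosphoryl)-6-methylhept-5-enoate F3.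
- MeI and CaCO3 in aqueous MeCN release the aldehyde (4R,5R,8Z)-4,8-dimethyl-1-oxo-5,10-bis(triethylsilyloxy)dec-8-en-4-yl (5Z)-7-acetoxy-2-(diethoxyphosphoryl)-6-methylhept-5-enoate F4.
- LiCl and DBU in dilute MeCN close the ring to (2Z)-5-{(7R)-7-[(1R,4Z)-4-methyl-1,6-bis(triethylsilyloxy)hex-4-en-1-yl]-7-methyl-2-oxo-2,5,6,7-tetrahydrooxepin-3-yl}-2-methylpent-2-en-1-yl acetate F5.
- HF·pyridine in THF removes both silyl groups, and the route is rejoined at 29.

Step 11. Acylation of the hindered axial tertiary alcohol may stall, with the activated acid diverted to N-acylurea. The fallback sets out from 16 and separates acylation from C–P bond formation. Bromoacetyl bromide and pyridine in CH2Cl2 at 0 °C, a small and very reactive acyl donor, should give (2R,3R)-2-[(3Z)-5-(tert-butyldimethylsilyloxy)-3-methylpent-3-en-1-yl]-6-methoxy-3-methyloxan-3-yl 2-bromoacetate F6. A Michaelis–Arbuzov reaction with P(OEt)3 at 110 °C then installs the phosphonate, and the route is rejoined at 18.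

**Further compounds**
F1 | step 10 | (3S,4R)-4-[(3Z)-5-(tert-butyldimethylsilyloxy)-3-methylpent-3-en-1-yl]-6-methoxy-1,5-dioxaspiro[2.5]octane | COC1CC[C@@]2(OC2)[C@@H](CC/C(C)=C\CO[Si](C)(C)C(C)(C)C)O1
F2 | step 19 | (3R,4R,7Z)-1-(1,3-dithian-2-yl)-4,9-dihydroxy-3,7-dimethylnon-7-en-3-yl (5Z)-7-acetoxy-2-(diethoxyphosphoryl)-6-methylhept-5-enoate | S1CCCSC1CC[C@@](C)(OC(=O)C(CC/C=C(C)\COC(C)=O)P(=O)(OCC)OCC)[C@@H](CC/C(C)=C\CO)O
F3 | step 19 | (3R,4R,7Z)-1-(1,3-dithian-2-yl)-3,7-dimethyl-4,9-bis(triethylsilyloxy)non-7-en-3-yl (5Z)-7-acetoxy-2-(diethoxyphosphoryl)-6-methylhept-5-enoate | S1CCCSC1CC[C@@](C)(OC(=O)C(CC/C=C(C)\COC(C)=O)P(=O)(OCC)OCC)[C@@H](CC/C(C)=C\CO[Si](CC)(CC)CC)O[Si](CC)(CC)CC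
F4 | step 19 | (4R,5R,8Z)-4,8-dimethyl-1-oxo-5,10-bis(triethylsilyloxy)dec-8-en-4-yl (5Z)-7-acetoxy-2-(diethoxyphosphoryl)-6-methylhept-5-enoate | O=CCC[C@@](C)(OC(=O)C(CC/C=C(C)\COC(C)=O)P(=O)(OCC)OCC)[C@@H](CC/C(C)=C\CO[Si](CC)(CC)CC)O[Si](CC)(CC)CC
F5 | step 19 | (2Z)-5-{(7R)-7-[(1R,4Z)-4-methyl-1,6-bis(triethylsilyloxy)hex-4-en-1-yl]-7-methyl-2-oxo-2,5,6,7-tetrahydrooxepin-3-yl}-2-methylpent-2-en-1-yl acetate | CC(=O)OC/C(C)=C\CCC1=CCC[C@](C)([C@H](O[Si](CC)(CC)CC)CC/C(C)=C\CO[Si](CC)(CC)CC)OC1=O
F6 | step 11 | (2R,3R)-2-[(3Z)-5-(tert-butyldimethylsilyloxy)-3-methylpent-3-en-1-yl]-6-methoxy-3-methyloxan-3-yl 2-bromoacetate | COC1CC[C@@](C)(OC(=O)CBr)[C@@H](CC/C(C)=C\CO[Si](C)(C)C(C)(C)C)O1
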